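**Remarks on the chemistry**

- Assumption: which mirror-image form of the phosphoramidite ligand gives (4R) in step 3 cannot be derived on paper. It is fixed by a first run, and the route is written for that form.
- Atom labels used throughout: ring O1, C2, C3, C4, C5. C3 carries the guaiacyl ring through C7; C4 carries the syringyl ring through the carbinol carbon C7′.

## Analysis of the target

The target 17 has one tetrahydrofuran ring (O1, C2–C5) in which both carbons next to oxygen, C2 and C5, are plain CH2 groups. C3 bears a 4-hydroxy-3-methoxybenzyl group (through C7) and C4 bears C7′, a secondary carbinol attached to a 4-hydroxy-3,5-dimethoxyphenyl ring. There are three contiguous stereocentres: C3 (R), C4 (R) and C7′ (S). The ring substituents are trans. The C7′ configuration is the one obtained when hydride reaches a C7′ ketone from the side of the C4 hydrogen while the carbonyl oxygen points toward C5 and O1.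

The sensitive groups are the two free phenols and the benzylic alcohol para to one of them, which ionises, eliminates and hydrogenolyses easily; both arenes are electron rich. The synthesis is hard because no heteroatom or carbonyl remains on the ring to steer C3 and C4, the two side chains differ only in benzylic oxidation level (C7 is CH2, C7′ is CHOH), and C7′ must be set relative to C4.

The strategy rests on the ring bonds O1–C2 and C3–C4. Cutting both leaves a three-atom unit O1–C5–C4 with an allylic terminus at C4, and a two-carbon unit C2–C3 that is the alkene of an aryl vinyl ketone whose carbonyl carbon is C7.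

## Retrosynthetic reasoning

**17 to 16.** The two phenol O–H bonds are traced to benzyl ethers. Benzyl is chosen because it survives organometallics, zerovalent palladium, base, ozone at low temperature and hydride, and both groups leave in one neutral final step.

**16 to 15.** The C7′–H bond is cut. Adding the aryl nucleophile to aldehyde 10 would put the aryl group where hydride has to go, because both the open and the chelated transition states direct attack anti to C3. Hydride addition to ketone 15 reverses the roles and should give the (S)-carbinol.

**15 to 14 to 10 and 12.** The C7′–aryl bond is cut, since it separates the syringyl ring as a nucleophile (aryllithium 13 from bromide 12, itself the benzyl ether of phenol 11) from aldehyde 10. This keeps the route convergent, and the carbinol epimer mixture 14 is converged by oxidation.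

**10 to 8.** The formyl carbon C7′ is traced to the terminal alkene of 8 by C=C cleavage. A vinyl group is inert in the preceding steps and is what an allylic alkylation leaves on C4.

**8 to 6.** The C7 methylene is traced to the ketone of 6. That ketone makes C3 nucleophilic for ring formation and lets C3 equilibrate to trans; the forward step must remove the oxygen without touching the vinyl group.

**6 to 3 and 4.** O1–C2 and C3–C4 are cut together. The polarity matches on both bonds: O1 is an alkoxide and C4 an allyl cation in the dipole that zerovalent palladium generates from carbonate 4, while C2 is the electrophilic and C3 the nucleophilic carbon of enone 3. One catalytic step gives the ring, two skeletal bonds and both ring stereocentres.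

**3 to 2 to 1.** Enone 3 comes from allylic alcohol 2 by oxidation, and 2 from commercial aldehyde 1 and a vinyl Grignard reagent, so the key step is reached in two routine steps.

## Alternatives that were turned down

**Alternative 1:** The C2–C3 bond of the protected target A2 is cut, leading back to alkoxyacetic acid A1.
- Forward key step: decarboxylation of A1 gives an O–CH2 radical that closes 5-exo onto styrene carbon C3, and the benzylic radical at C7 is then reduced.
- For: C7 arrives as CH2 with no ketone to remove. C7′ is set in the open chain and needs no oxidation–reduction correction. Only two deprotections follow A2. On end-game economy this is stronger than the chosen route.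
- Against: A1 must already carry C4 and C7′ in the right configuration, the E-styrene and the glycolic ether, which means a long linear sequence. C3 is set kinetically in a chair-like transition state biased by one substituent only, and it cannot be corrected later because C3 in A2 has no acidifying group.
- Comparison: the chosen route sets C3 under thermodynamic control and takes the absolute configuration from a catalyst acting on two simple components.

**Alternative 2:** C2–C3 and C4–C5 of acyl oxazolidinone A5 are cut.
- Forward key step: the parent carbonyl ylide, released from silyl ether A3 by fluoride, adds across the E-alkene of enoyl imide A4, whose chiral auxiliary is of the sense that gives the (3R,4R) tetrahydrofuran.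
- For: trans follows stereospecifically from the alkene geometry, C7 is already CH2, and the C4 carboxyl is close to ketone 15. Downstream it is shorter than the chosen route (no deoxygenation, no alkene cleavage, no alcohol oxidation).
- Against: facial control relies on the auxiliary in a thermal, non-chelated addition of a very small dipole. The C7 methylene of A4 lies between an arene and an enoyl group, so base or fluoride can move the alkene into conjugation with the arene. The unstabilised ylide must be used in excess, and the auxiliary is stoichiometric.
- Comparison: the chosen route offers catalytic absolute control and partners without this isomerisation problem.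

**Alternative 3:** C4–C5 of aldehyde A7 (the same compound as 10) is cut, back to the seven-membered enol acetal A6.
- Forward key step: a Lewis acid opens the O–CH2–O acetal and the enolate carbon recloses on the oxocarbenium carbon.
- For: the aldehyde level and the C7 methylene are reached directly, and trans is the thermodynamic outcome. If A6 were in hand it would replace steps 1–5, so it is stronger on step economy.
- Against: the acetal carbon is unsubstituted, so ionisation gives an unstabilised oxocarbenium ion and closure is 5-endo at that ion. The single stereocentre of A6 (an sp3 benzyl-bearing carbon on a seven-membered ring) has no direct catalytic asymmetric entry.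
- Comparison: the chosen route moves the risk into one catalytic step fed by commercial or two-step materials.

Key step: step 3

## Route

Step 1
Reactants: 1 4-(benzyloxy)-3-methoxybenzaldehyde
Product: 2 1-[4-(benzyloxy)-3-methoxyphenyl]prop-2-en-1-ol (racemic)
Conditions: CH2=CHMgBr, THF, −78 to 0 °C; aq NH4Cl
Reagents that add atoms: vinylmagnesium bromide, C=C[Mg]Br
Why: 1,2-Addition of a Grignard reagent to an aromatic aldehyde; the new carbinol centre is of no consequence because it is oxidised in step 2.

Step 2
Reactants: 2 1-[4-(benzyloxy)-3-methoxyphenyl]prop-2-en-1-ol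
Product: 3 1-[4-(benzyloxy)-3-methoxyphenyl]prop-2-en-1-one
Conditions: activated MnO2, CH2Cl2, rt; filtered, concentrated cold and used at once
Reagents that add atoms: none
Why: MnO2 oxidises benzylic allylic alcohols selectively under neutral heterogeneous conditions, so the polymerisation-prone aryl vinyl ketone is obtained by filtration alone.

Step 3
Reactants: 3 1-[4-(benzyloxy)-3-methoxyphenyl]prop-2-en-1-one; 4 4-vinyl-1,3-dioxolan-2-one (racemic)
Product: 6 [4-(benzyloxy)-3-methoxyphenyl][(3R,4R)-4-vinyltetrahydrofuran-3-yl]methanone, via cis-ketone 5 (not isolated)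
Conditions: Pd2(dba)3·CHCl3 (2.5 mol %), L* (10 mol %; BINOL-derived N,N-bis(1-phenylethyl)phosphoramidite, the diastereomer with the axis unlike both phenylethyl centres, in the mirror-image form that gives 6), THF, 0 °C to rt, 3 added slowly to 4 (1.5 equiv); then DBU (0.2 equiv), rt
Reagents that add atoms: none
Why: Proposed new method: zerovalent palladium ionises the allylic C–O bond of 4 with loss of CO2 to a π-allylpalladium cation carrying a primary alkoxide; the alkoxide adds to the unsubstituted β-carbon of 3 (O1–C2) and the resulting ketone enolate alkylates the internal allyl terminus (C3–C4), releasing the catalyst. The closest known reaction type is the palladium-catalysed decarboxylative (3+2) annulation of vinylethylene carbonates with doubly activated alkenes, together with the allylic alkylation of ketone enolates; a singly activated, enolisable vinyl ketone combined with the unsubstituted carbonate 4 lies outside what has been shown. The tetrahydrofuran closes in a 5-exo allylic alkylation with the remaining alkene outside the ring, and attack at the internal rather than the terminal allyl carbon is secured by ring size, the alternative being a seven-membered ether. C4 is set by the phosphoramidite on palladium: the diastereomeric π-allyl complexes from racemic 4 should interconvert by π-σ-π isomerisation faster than the enolate attacks, so both enantiomers of 4 funnel to (4R). C3 lies α to the ketone and is set under thermodynamic control, DBU converting cis isomer 5 into trans ketone 6. The step needs conjugate addition rather than addition to the carbonyl group, and ring closure before the enolate meets a second molecule of 3; the unhindered β-methylene of 3 and the poor stability of an aryl ketone hemiketal alkoxide favour the first, and slow addition of 3 should secure the second.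

Step 4
Reactants: 6 [4-(benzyloxy)-3-methoxyphenyl][(3R,4R)-4-vinyltetrahydrofuran-3-yl]methanone
Product: 8 (3R,4R)-3-[4-(benzyloxy)-3-methoxybenzyl]-4-vinyltetrahydrofuran, via benzylic alcohol 7 (not isolated)
Conditions: Et3SiH (4 equiv), CF3CO2H, CH2Cl2, 0 °C to rt
Reagents that add atoms: none
Why: Ionic hydrogenation: the protonated ketone takes hydride to give 7, which ionises to a para-alkoxybenzylic cation that is reduced again, while the monosubstituted alkene and the ring ether offer no comparably stabilised cation. No stereocentre is formed, and C3 keeps its configuration as long as hydride capture is faster than loss of the C3 proton.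

Step 5
Reactants: 8 (3R,4R)-3-[4-(benzyloxy)-3-methoxybenzyl]-4-vinyltetrahydrofuran
Product: 10 (3R,4R)-4-[4-(benzyloxy)-3-methoxybenzyl]tetrahydrofuran-3-carbaldehyde, via secondary ozonide 9 (not isolated)
Conditions: O3, CH2Cl2, −78 °C, Sudan Red 7B end point; then PPh3, −78 °C to rt
Reagents that add atoms: ozone, [O-][O+]=O
Why: Ozonolysis with reductive work-up; the terminal alkene reacts much faster than the alkoxyarenes or the benzyl ether when the ozone feed stops at the indicator end point. The carbon now α to the aldehyde (C4) is already in its thermodynamically preferred trans arrangement to C3.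

Step 6
Reactants: 11 4-bromo-2,6-dimethoxyphenol
Product: 12 2-(benzyloxy)-5-bromo-1,3-dimethoxybenzene
Conditions: BnBr, K2CO3, DMF, 60 °C
Reagents that add atoms: benzyl bromide, BrCc1ccccc1
Why: Williamson ether synthesis on an acidic, flanked phenol.

Step 7
Reactants: 10 (3R,4R)-4-[4-(benzyloxy)-3-methoxybenzyl]tetrahydrofuran-3-carbaldehyde; 12 2-(benzyloxy)-5-bromo-1,3-dimethoxybenzene
Product: 14 [4-(benzyloxy)-3,5-dimethoxyphenyl]{(3R,4R)-4-[4-(benzyloxy)-3-methoxybenzyl]tetrahydrofuran-3-yl}methanol (both C7′ epimers), via aryllithium 13 (not isolated)
Conditions: 12, n-BuLi, THF, −78 °C; then 10, −78 °C; aq NH4Cl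
Reagents that add atoms: none
Why: Bromine–lithium exchange followed by 1,2-addition of the aryllithium to the aldehyde, which at −78 °C should outrun enolisation. Attack anti to C3 is expected to favour the (R)-carbinol, the epimer not wanted, so the mixture is carried on and corrected through the ketone.

Step 8
Reactants: 14 [4-(benzyloxy)-3,5-dimethoxyphenyl]{(3R,4R)-4-[4-(benzyloxy)-3-methoxybenzyl]tetrahydrofuran-3-yl}methanol (both C7′ epimers)
Product: 15 [4-(benzyloxy)-3,5-dimethoxyphenyl]{(3R,4R)-4-[4-(benzyloxy)-3-methoxybenzyl]tetrahydrofuran-3-yl}methanone
Conditions: Dess–Martin periodinane, NaHCO3, CH2Cl2, 0 °C to rt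
Reagents that add atoms: none
Why: Dess–Martin oxidation of a secondary benzylic alcohol under buffered conditions; both epimers converge on one ketone, and C4, now α to it, stays in the favoured trans arrangement.

Step 9
Reactants: 15 [4-(benzyloxy)-3,5-dimethoxyphenyl]{(3R,4R)-4-[4-(benzyloxy)-3-methoxybenzyl]tetrahydrofuran-3-yl}methanone
Product: 16 (S)-[4-(benzyloxy)-3,5-dimethoxyphenyl]{(3R,4R)-4-[4-(benzyloxy)-3-methoxybenzyl]tetrahydrofuran-3-yl}methanol
Conditions: Zn(BH4)2 (ethereal stock solution), Et2O/CH2Cl2, −78 to −30 °C; aq NH4Cl
Reagents that add atoms: none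
Why: Chelation-controlled hydride reduction: zinc bridges the carbonyl oxygen and ring oxygen O1 in a six-membered chelate that holds the carbonyl syn to C5, and hydride enters from the face of the C4 hydrogen, away from C3 and its benzyl group, which gives the (S)-carbinol. The open (Felkin–Anh) transition state with C3 as the large group predicts the same face, so substrate control should not depend on the chelate alone.

Step 10
Reactants: 16 (S)-[4-(benzyloxy)-3,5-dimethoxyphenyl]{(3R,4R)-4-[4-(benzyloxy)-3-methoxybenzyl]tetrahydrofuran-3-yl}methanol
Product: 17 (S)-(4-hydroxy-3,5-dimethoxyphenyl)[(3R,4R)-4-(4-hydroxy-3-methoxybenzyl)tetrahydrofuran-3-yl]methanol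
Conditions: H2 (1 atm), 10% Pd/C, EtOAc/EtOH, rt, stopped after 2 equiv H2
Reagents that add atoms: none
Why: Hydrogenolysis of two aryl benzyl ethers in a neutral solvent; these cleave much faster than a secondary benzylic alcohol, and no stereocentre is touched.

## Compound list

1 | 4-(benzyloxy)-3-methoxybenzaldehyde | COc1cc(C=O)ccc1OCc1ccccc1 | starting material
2 | 1-[4-(benzyloxy)-3-methoxyphenyl]prop-2-en-1-ol (racemic) | COc1cc(C(O)C=C)ccc1OCc1ccccc1 | intermediate
3 | 1-[4-(benzyloxy)-3-methoxyphenyl]prop-2-en-1-one | COc1cc(C(=O)C=C)ccc1OCc1ccccc1 | intermediate
4 | 4-vinyl-1,3-dioxolan-2-one (racemic) | C=CC1COC(=O)O1 | starting material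
5 | [4-(benzyloxy)-3-methoxyphenyl][(3S,4R)-4-vinyltetrahydrofuran-3-yl]methanone (cis) | COc1cc(C(=O)[C@@H]2COC[C@@H]2C=C)ccc1OCc1ccccc1 | intermediate
6 | [4-(benzyloxy)-3-methoxyphenyl][(3R,4R)-4-vinyltetrahydrofuran-3-yl]methanone (trans) | COc1cc(C(=O)[C@H]2COC[C@@H]2C=C)ccc1OCc1ccccc1 | intermediate
7 | [4-(benzyloxy)-3-methoxyphenyl][(3R,4R)-4-vinyltetrahydrofuran-3-yl]methanol (either carbinol epimer) | COc1cc(C(O)[C@H]2COC[C@@H]2C=C)ccc1OCc1ccccc1 | intermediate
8 | (3R,4R)-3-[4-(benzyloxy)-3-methoxybenzyl]-4-vinyltetrahydrofuran | COc1cc(C[C@H]2COC[C@@H]2C=C)ccc1OCc1ccccc1 | intermediate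
9 | secondary ozonide of 8: 1,2,4-trioxolane carrying the (3R,4R)-4-[4-(benzyloxy)-3-methoxybenzyl]tetrahydrofuran-3-yl group on C3 (either epimer at that carbon) | COc1cc(C[C@H]2COC[C@@H]2C2OCOO2)ccc1OCc1ccccc1 | intermediate
10 | (3R,4R)-4-[4-(benzyloxy)-3-methoxybenzyl]tetrahydrofuran-3-carbaldehyde | COc1cc(C[C@H]2COC[C@@H]2C=O)ccc1OCc1ccccc1 | intermediate
11 | 4-bromo-2,6-dimethoxyphenol | COc1cc(Br)cc(OC)c1O | starting material
12 | 2-(benzyloxy)-5-bromo-1,3-dimethoxybenzene | COc1cc(Br)cc(OC)c1OCc1ccccc1 | intermediate
13 | [4-(benzyloxy)-3,5-dimethoxyphenyl]lithium | [Li]c1cc(OC)c(OCc2ccccc2)c(OC)c1 | intermediate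
14 | [4-(benzyloxy)-3,5-dimethoxyphenyl]{(3R,4R)-4-[4-(benzyloxy)-3-methoxybenzyl]tetrahydrofuran-3-yl}methanol (both C7′ epimers) | COc1cc(C[C@H]2COC[C@@H]2C(O)c2cc(OC)c(OCc3ccccc3)c(OC)c2)ccc1OCc1ccccc1 | intermediate
15 | [4-(benzyloxy)-3,5-dimethoxyphenyl]{(3R,4R)-4-[4-(benzyloxy)-3-methoxybenzyl]tetrahydrofuran-3-yl}methanone | COc1cc(C[C@H]2COC[C@@H]2C(=O)c2cc(OC)c(OCc3ccccc3)c(OC)c2)ccc1OCc1ccccc1 | intermediate
16 | (S)-[4-(benzyloxy)-3,5-dimethoxyphenyl]{(3R,4R)-4-[4-(benzyloxy)-3-methoxybenzyl]tetrahydrofuran-3-yl}methanol | COc1cc(C[C@H]2COC[C@@H]2[C@H](O)c2cc(OC)c(OCc3ccccc3)c(OC)c2)ccc1OCc1ccccc1 | intermediate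
17 | (S)-(4-hydroxy-3,5-dimethoxyphenyl)[(3R,4R)-4-(4-hydroxy-3-methoxybenzyl)tetrahydrofuran-3-yl]methanol | COc1cc(C[C@H]2COC[C@@H]2[C@H](O)c2cc(OC)c(O)c(OC)c2)ccc1O | target

## Step count and least certain steps

Total: 10 steps. Longest linear sequence: 9 steps (1–5 and 7–10); step 6 is a one-step side branch.

**Step 3 (key step; the one step labelled as a proposed new method).**
- What may go wrong: chain Michael oligomerisation of 3 started by the alkoxide or the enolate may outrun ring closure. Enantiocontrol may erode if the π-allyl complexes equilibrate too slowly or if the ligand differentiates an allyl terminus without a second substituent poorly. Retro-oxa-Michael ring opening may occur during the DBU equilibration.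
- Fallback (known chemistry): it sets out from 1, returns at 8, and so also bypasses step 4. Aldehyde 1 is reduced with NaBH4 to [4-(benzyloxy)-3-methoxyphenyl]methanol F1 and converted with PBr3 into 1-(benzyloxy)-4-(bromomethyl)-2-methoxybenzene F2. Rhodium-catalysed asymmetric conjugate addition of potassium vinyltrifluoroborate to 2(5H)-furanone ([Rh(cod)Cl]2, the BINAP antipode that gives the S product, aqueous dioxane) gives (S)-4-vinyldihydrofuran-2(3H)-one F3. Its lithium enolate (LiN(SiMe3)2, THF, −78 °C) is alkylated by F2 anti to the vinyl group to give (3R,4R)-3-[4-(benzyloxy)-3-methoxybenzyl]-4-vinyldihydrofuran-2(3H)-one F4. LiAlH4 reduces this to (2R,3R)-2-[4-(benzyloxy)-3-methoxybenzyl]-3-vinylbutane-1,4-diol F5, and cyclodehydration through a monotosylate (n-BuLi, TsCl, then n-BuLi, THF) closes the ring to 8. Either primary hydroxyl may be activated, since both displacements give the same ether and no stereocentre is involved.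

**Step 4.**
- What may go wrong: loss of configuration at C3 through elimination of the benzylic cation to a styrene and reprotonation; partial acid cleavage of the aryl benzyl ether; slow addition of CF3CO2H to the alkene.
- Fallback without a cation at C7: from 6, condensation with TsNHNH2 (EtOH, catalytic AcOH) gives the N-tosylhydrazone of 6 F6. Catecholborane (CHCl3, 0 °C) followed by NaOAc·3H2O at reflux reduces the C=N bond and expels sulfinate and nitrogen, returning to the route at 8.

**Step 9.**
- What may go wrong: insufficient facial selectivity if the ring ether binds zinc weakly and the trans benzyl group on C3 shields its face only modestly.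
- Fallback moving from substrate control to catalyst control: from 15, Corey–Bakshi–Shibata reduction with (R)-2-methyl-CBS-oxazaborolidine and BH3·SMe2 (THF, −20 °C), in which the aryl group acts as the large substituent, returns to the route at 16. It makes no new compound (F0).

**Step 10.**
- What may go wrong: over-reduction, meaning hydrogenolysis of the C7′–O bond once the para phenol is free, or acid-promoted ionisation of the product on the catalyst surface.
- Fallback that reverses the order of the last two operations: from 15, hydrogenolysis at the ketone level (H2, Pd/C, EtOAc), where there is no benzylic C–O bond to lose, gives (4-hydroxy-3,5-dimethoxyphenyl)[(3R,4R)-4-(4-hydroxy-3-methoxybenzyl)tetrahydrofuran-3-yl]methanone F7. Reduction with excess LiBH(s-Bu)3 (THF, −78 °C; the first two equivalents are consumed by the phenols) from the same face returns to the route at 17.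

## Further compounds

F1 | step 3 | [4-(benzyloxy)-3-methoxyphenyl]methanol | COc1cc(CO)ccc1OCc1ccccc1
F2 | step 3 | 1-(benzyloxy)-4-(bromomethyl)-2-methoxybenzene | COc1cc(CBr)ccc1OCc1ccccc1
F3 | step 3 | (S)-4-vinyldihydrofuran-2(3H)-one | C=C[C@H]1COC(=O)C1
F4 | step 3 | (3R,4R)-3-[4-(benzyloxy)-3-methoxybenzyl]-4-vinyldihydrofuran-2(3H)-one | COc1cc(C[C@H]2C(=O)OC[C@@H]2C=C)ccc1OCc1ccccc1
F5 | step 3 | (2R,3R)-2-[4-(benzyloxy)-3-methoxybenzyl]-3-vinylbutane-1,4-diol | COc1cc(C[C@@H](CO)[C@H](CO)C=C)ccc1OCc1ccccc1
F6 | step 4 | N-tosylhydrazone of 6 | COc1cc(C(=NNS(=O)(=O)c2ccc(C)cc2)[C@H]2COC[C@@H]2C=C)ccc1OCc1ccccc1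
F0 | step 9 | none | none
F7 | step 10 | (4-hydroxy-3,5-dimethoxyphenyl)[(3R,4R)-4-(4-hydroxy-3-methoxybenzyl)tetrahydrofuran-3-yl]methanone | COc1cc(C[C@H]2COC[C@@H]2C(=O)c2cc(OC)c(O)c(OC)c2)ccc1O
A1 | alternative 1 | alkoxyacetic acid with the silyl-protected carbinol and the E-styrene (radical precursor) | OC(=O)COC[C@@H](/C=C/c1ccc(OCc2ccccc2)c(OC)c1)[C@H](O[Si](C)(C)C(C)(C)C)c1cc(OC)c(OCc2ccccc2)c(OC)c1
A2 | alternative 1 | O-tert-butyldimethylsilyl, di-O-benzyl protected target | COc1cc(C[C@H]2COC[C@@H]2[C@H](O[Si](C)(C)C(C)(C)C)c2cc(OC)c(OCc3ccccc3)c(OC)c2)ccc1OCc1ccccc1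
A3 | alternative 2 | chloromethyl (trimethylsilyl)methyl ether | C[Si](C)(C)COCCl
A4 | alternative 2 | 4-benzyl-3-[(E)-4-(4-benzyloxy-3-methoxyphenyl)but-2-enoyl]oxazolidin-2-one (hand of the auxiliary not drawn here or in A5) | COc1cc(C/C=C/C(=O)N2C(Cc3ccccc3)COC2=O)ccc1OCc1ccccc1
A5 | alternative 2 | trans-4-(4-benzyloxy-3-methoxybenzyl)tetrahydrofuran-3-carbonyl oxazolidinone | COc1cc(C[C@H]2COC[C@@H]2C(=O)N2C(Cc3ccccc3)COC2=O)ccc1OCc1ccccc1
A6 | alternative 3 | 5-(4-benzyloxy-3-methoxybenzyl)-4,5-dihydro-1,3-dioxepine | COc1cc(C[C@H]2COCOC=C2)ccc1OCc1ccccc1
A7 | alternative 3 | trans-4-(4-benzyloxy-3-methoxybenzyl)tetrahydrofuran-3-carbaldehyde | COc1cc(C[C@H]2COC[C@@H]2C=O)ccc1OCc1ccccc1
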